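The decision is whether to raise the nucleophile from its charge in ash to its charge in oak, with the electrophile held and the flask stopped at the same hour.

common to all: electrophile 0.050 M; gas 3.4 mM (held)
- zeta: nucleophile 0.034 M; scavenger 0.040 M (fed, over 15 min); run made earlier
- delta: nucleophile 0.048 M; scavenger 0.040 M (fed, over 15 min); run made earlier
- gamma: nucleophile 0.041 M; scavenger 0.040 M (fed, over 15 min); run made earlier
- ash: nucleophile 0.0400 M; scavenger 0.0400 M (fed, over 15 min); time 1.0 h
- oak: nucleophile 0.0520 M; scavenger 0.0400 M (fed, over 15 min); time 1.0 h

| run | time / min | electrophile / % | target / % |
|---|---|---|---|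
| zeta | 2.50 | 95.1 | 4.6 |
| zeta | 5.00 | 91.2 | 9.4 |
| zeta | 8.00 | 87.2 | 12.9 |
| zeta | 15.0 | 81.7 | 18.1 |
| zeta | 30.0 | 74.6 | 25.0 |
| delta | 2.50 | 92.9 | 8.0 |
| delta | 8.00 | 81.9 | 17.7 |
| delta | 15.0 | 74.5 | 25.1 |
| delta | 20.0 | 71.3 | 28.6 |
| delta | 30.0 | 66.8 | 32.8 |
| gamma | 2.50 | 93.8 | 6.9 |
| gamma | 8.00 | 84.0 | 15.4 |
| gamma | 15.0 | 77.8 | 22.0 |
| gamma | 20.0 | 75.0 | 25.1 |
| gamma | 30.0 | 70.6 | 29.6 |

(each reading ± 0.3 percentage points)

- what was read earlier has a scatter of 0.3 percentage points, one standard deviation
- at the start none of the gas is in solution
- a reading or a percentage of target counts all its forms, free or not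

- part of the electrophile that has reacted at the end, ash
- part of the electrophile that has reacted at the end, oak
- what raising the concentration of nucleophile from its lowest to its highest value here does to the part of the electrophile that has reacted (changes below 5 percentage points count as none) (it rises / it falls / no change)

Ines reasons from the equation: one nucleophile takes one electrophile, and in ash the nucleophile is the limiting reagent, 0.0400 M against 0.050 M. Her symmetric case therefore turns each extra nucleophile into one more reacted electrophile for as long as electrophile stands against it. Oak's 0.0520 M is more than the 0.050 M of electrophile, so on her equation the step from ash to oak is worth at most 20.0% of the electrophile charged.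

Tom reasons from the readings. Between 15.0 min and 30.0 min the electrophile falls by 7.1 percentage points in zeta and by 7.7 points in delta, although delta holds more nucleophile, and each reading carries a scatter of 0.3 points. The gap between these two runs is already 7.2 points at 15.0 min, so he expects extra nucleophile to pay early and then stop paying.

To compare the two views on one scale, take the return, the extra electrophile reacted per extra nucleophile charged, where one is Ines's symmetric case and zero means that nucleophile does nothing. Zeta and delta at 30.0 min give a return of 0.279. Applied to the step from ash to oak, this gives a rise of 6.7 points, which is more than the mark of 5 points, so I commit to "it rises", though by far less than Ines says.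

The forecast, on Tom's side because “all runs show nearly the same slow tail”, gives 39% for ash and 44.5% for oak, a gap of 5.5 points against the 6.7 points from the return, and says it rises.

The flask gives 35.9% for ash and 43.9% for oak: it rises, by 8 points.

    electrophile + nucleophile → acid set free + target (k = 0.747 /M/min)
    nucleophile + acid set free ⇌ protonated nucleophile, settled at all times (K = 2200 /M)
    acid set free + free base ⇌ salt of the base, settled at all times (K = 680 /M)
    nucleophile + acid set free ⇌ idle adduct A, settled at all times (K = 45.0 /M)
    acid set free + scavenger → scavenged by-product (k = 5.55 /M/min)
    gas ⇌ free base, rate k6*(csat - [free base]) (kL = 17.2 /min)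
    nucleophile + target ⇌ idle adduct B, settled at all times (K = 321 /M)

Between ash and oak the return over the hour is 0.333, and after 10.0 h it is 0.479, higher but still below one, so it moves towards Ines's value without reaching it at that time. In oak at 1.0 h, the half-lives of electrophile by its step with nucleophile, 3.0 h, and of scavenger by its step with acid set free, 2.1 h, are both longer than the time run. There 56% of the electrophile and 82% of the scavenger still stand unbound. For a neighbour of oak with 0.031 M of nucleophile, the return gives 32.2%; the flask gives 29.5%.

The readings were generated by integration with made-up constants.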